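Bench note on the flask. The easy count comes first: in the north run electrophile reads 0% and target 71%, so about 2.90 mM went elsewhere, near the 4 mM of protic impurity.

| flask | electrophile | nucleophile | protic impurity | remark | time |
|---|---|---|---|---|---|
| north | 10 mM | 24 mM | 4 mM | run made earlier |  |
| south-west | 40 mM | 24 mM | 4 mM | run made earlier |  |
| south-east | 20 mM | 48 mM | 4 mM | run made earlier |  |
| flask | 20 mM | 24.0 mM | 4.00 mM |  | 5.0 h |

| run | time / h | electrophile / % | target / % |
|---|---|---|---|
| north | 0.500 | 0 | 71 |
| north | 1.33 | 0 | 71 |
| north | 2.50 | 1 | 72 |
| north | 4.00 | 0 | 70 |
| south-west | 0.500 | 58 | 32 |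
| south-west | 1.33 | 51 | 37 |
| south-west | 2.50 | 55 | 39 |
| south-west | 4.00 | 52 | 42 |
| south-east | 0.500 | 2 | 83 |
| south-east | 1.33 | 2 | 85 |
| south-east | 2.50 | 0 | 82 |
| south-east | 4.00 | 0 | 79 |

(scatter of a reading: 2 percentage points)

- what was read earlier has a scatter of 2 percentage points, one standard deviation
- the earlier runs do not show how much of nucleophile is bound; that part of a forecast is a guess

1. part of the electrophile that has reacted at 5.0 h
2. share of the unused nucleophile that is free and not bound as protonated nucleophile, at 5.0 h

Suppose protic impurity takes electrophile one for one, while each target costs two nucleophile, one to react and one to bind the acid it sets free. In this flask nucleophile is then the limiting reagent, and the flask's stall mark is 16.0 mM: half the charged [nucleophile] plus the charged [protic impurity]. The south-west run has the same mark; its readings put the electrophile used at 16.8 mM at 0.500 h and 19.2 mM at 4.00 h, so that run read near the mark at first and past it at the last reading. For this flask the mark is 80.0% of the electrophile, and this reckoning expects a creep beyond that by 5.0 h, by an amount the runs leave open. The flask stays closed: added nucleophile moves the mark.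

The forecast gives 80% reacted and 10% free, “leaving only a slow leak of free nucleophile”; its figure for reacted electrophile comes by a count of its own, not from the mark above.

    electrophile + protic impurity → quenched substrate (k = 0.904 M⁻¹ s⁻¹)
    nucleophile + acid set free ⇌ protonated nucleophile, settled at all times (K = 40700 M⁻¹)
    electrophile + nucleophile → acid set free + target (k = 0.292 M⁻¹ s⁻¹)

The flask gives 89.0% reacted and 0.666% free, so 17.8 mM of electrophile has reacted, 1.80 mM past the mark. Its acid set free stands at 3.66 mM, and half of that is 1.83 mM, close to the overshoot. The neighbour with 50 mM of electrophile has the same mark and has used 21.5 mM, which is 5.50 mM past it, with acid set free at 11.1 mM, half of which is 5.55 mM.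

Readings and results are calculated for substances that don't exist; noise was put on by code.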